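**Plan**
1. Numbering: each half is a naphthalen-1(4H)-one (C1–C8a, primed in the second half). Ring A is the arene, ring B is the enolised dione ring C1–C2–C3–C4–C4a–C8a, and C9 is the bridging CH2.
2. Retrosynthesis: the two aryl–acetyl bonds at C7 and C7' and the four O-methyl groups of a tetramethyl ether are removed first. The bridge is then cut at C2–C9 and C9–C2', and each ring B at C2–C3, which leads to formaldehyde and two molecules of an ortho-acetyl aryl isobutyrate.
3. That keto ester goes back to methyl (3,5-dimethoxyphenyl)acetate by cutting the two benzylic C–CH3 bonds and the aryl–acetyl bond (through an aryl bromide).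
4. Enabling feature: C2 of ring B is the central carbon of a 1,3-dicarbonyl unit (C1=O, C3–OH) and is bonded to C3 and to C9, so both bonds can be made from C2 as an enolate carbon. C4 is quaternary, which leaves the ester partner without α-hydrogen.
5. Forward: ring A is bought. Bromination, coupling and double methylation give the keto ester; one pot then closes ring B in both halves and joins them through C9; ether cleavage and ring acetylation finish the synthesis.
6. Stereochemistry: the target has no stereocentre and no configured double bond, so none has to be set.

Key step: step 4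

Remark: the target and the bis-diones 10 and 11 are written as the 3-hydroxy-1(4H)-one enol tautomers of the target SMILES. They equilibrate with the diketo forms, and 8 and 9 are written as diketones.

**Route**

Step 1
Reactants: 1 methyl 2-(3,5-dimethoxyphenyl)acetate
Product: 2 methyl 2-(2-bromo-3,5-dimethoxyphenyl)acetate
Conditions: NBS (1.0 equiv), MeCN, 0 °C to rt
Reagents that add atoms: N-bromosuccinimide, O=C1CCC(=O)N1Br
Why: Electrophilic aromatic bromination should occur at the ring carbon ortho to the side chain, which is para to one methoxy group and ortho to the other and less crowded than the position between the two methoxy groups, and one equivalent at low temperature limits dibromination.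

Step 2
Reactants: 2 methyl 2-(2-bromo-3,5-dimethoxyphenyl)acetate; 3 tributyl(1-ethoxyvinyl)stannane
Product: 4 methyl 2-[2-(1-ethoxyvinyl)-3,5-dimethoxyphenyl]acetate
Conditions: Pd(PPh3)4 (5 mol %), toluene, 110 °C; chromatography on K2CO3-doped silica
Reagents that add atoms: none
Why: In this Stille coupling zerovalent palladium inserts into the aryl C–Br bond and the stannane transfers its 1-ethoxyvinyl group, a base-stable masked acetyl; no base is present, so the acidic benzylic CH2 is untouched, and the basic silica removes tin residues without hydrolysing the enol ether.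

Step 3
Reactants: 4 methyl 2-[2-(1-ethoxyvinyl)-3,5-dimethoxyphenyl]acetate
Product: 6 methyl 2-(2-acetyl-3,5-dimethoxyphenyl)-2-methylpropanoate, via gem-dimethyl enol ether 5 (not isolated)
Conditions: NaH (2.5 equiv), MeI (3 equiv), DMF, 0 °C to rt; then 1 M HCl, THF, rt
Reagents that add atoms: iodomethane, CI; water, O
Why: Twofold enolate C-alkylation of the arylacetate should build the quaternary benzylic carbon while the ketone is still masked as an enol ether that can neither enolise nor be attacked, and dilute acid then hydrolyses the enol ether to the methyl ketone.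

Step 4
Reactants: 6 methyl 2-(2-acetyl-3,5-dimethoxyphenyl)-2-methylpropanoate (two molecules); 7 formaldehyde
Product: 10 2,2'-methylenebis(3-hydroxy-6,8-dimethoxy-4,4-dimethylnaphthalen-1(4H)-one), via monomeric 1,3-dione 8 (not isolated), via 2-methylidene dione 9 (not isolated)
Conditions: NaOMe (3 equiv), MeOH, 65 °C; then AcOH to pH 6, 37% aq CH2O (0.5 equiv per 6), rt to 40 °C
Reagents that add atoms: none
Why: Methoxide reversibly forms the enolate of the acetyl group of 6, whose carbon attacks the neighbouring ester carbonyl and expels methoxide (intramolecular Claisen condensation of the Dieckmann type), forming C2–C3 and ring B; deprotonation of dione 8 to its sodium enolate makes the closure irreversible, and both molecules close in the same way. Each ring B closes in the favoured 6-(enolendo)-exo-trig mode. Once the medium is buffered with AcOH, C2 of one diketonate adds to formaldehyde and water is lost (Knoevenagel condensation) to give enedione 9, and C2 of a second diketonate adds to its exocyclic methylene carbon (Michael addition), forming C2–C9 and C9–C2'. The closest known reactions are the alkoxide cyclisation of ortho-acylaryl acetic esters to naphthalene-1,3-diones and the coupling of dimedone-type 1,3-diones with formaldehyde in acetate buffer to methylenebis(1,3-diones). No stereocentre is created, so only chemoselectivity and stoichiometry matter. Because C4 is quaternary the ester has no α-hydrogen and only the acetyl group can be the nucleophile; C2 of 8 is the only carbon acid ionised in the buffer, so formaldehyde reacts there and not on ring A; and half an equivalent of formaldehyde, with 9 far more electrophilic than formaldehyde towards the diketonate, should stop the sequence at the bridged dimer.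

Step 5
Reactants: 10 2,2'-methylenebis(3-hydroxy-6,8-dimethoxy-4,4-dimethylnaphthalen-1(4H)-one)
Product: 11 2,2'-methylenebis(3,6,8-trihydroxy-4,4-dimethylnaphthalen-1(4H)-one)
Conditions: BBr3 (10 equiv), CH2Cl2, −78 °C to rt; then H2O
Reagents that add atoms: none
Why: In this Lewis-acid ether cleavage BBr3 coordinates each aryl methyl ether oxygen and bromide removes the methyl group by SN2, the C8 and C8' ethers being helped by chelation to the C1 carbonyl, while the enolised diones are only converted into borates that hydrolyse on work-up.

Step 6
Reactants: 11 2,2'-methylenebis(3,6,8-trihydroxy-4,4-dimethylnaphthalen-1(4H)-one)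
Product: 12 2,2'-methylenebis(7-acetyl-3,6,8-trihydroxy-4,4-dimethylnaphthalen-1(4H)-one) (target)
Conditions: Ac2O (2.5 equiv), BF3·OEt2, 1,4-dioxane, rt to 50 °C; then H2O
Reagents that add atoms: acetic anhydride, CC(=O)OC(C)=O
Why: Friedel–Crafts C-acetylation of each resorcinol ring should go to C7, which is ortho to both hydroxyls, meta to the C1 carbonyl and gives a ketone hydrogen-bonded on both sides, whereas the only other free position, C5, is shielded by the peri gem-dimethyl group at C4.

**Compound list**
1 | methyl 2-(3,5-dimethoxyphenyl)acetate | COC(=O)Cc1cc(OC)cc(OC)c1 | starting material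
2 | methyl 2-(2-bromo-3,5-dimethoxyphenyl)acetate | COC(=O)Cc1cc(OC)cc(OC)c1Br | intermediate
3 | tributyl(1-ethoxyvinyl)stannane | CCCC[Sn](CCCC)(CCCC)C(=C)OCC | starting material
4 | methyl 2-[2-(1-ethoxyvinyl)-3,5-dimethoxyphenyl]acetate | CCOC(=C)c1c(OC)cc(OC)cc1CC(=O)OC | intermediate
5 | methyl 2-[2-(1-ethoxyvinyl)-3,5-dimethoxyphenyl]-2-methylpropanoate | CCOC(=C)c1c(OC)cc(OC)cc1C(C)(C)C(=O)OC | intermediate (not isolated)
6 | methyl 2-(2-acetyl-3,5-dimethoxyphenyl)-2-methylpropanoate | COC(=O)C(C)(C)c1cc(OC)cc(OC)c1C(C)=O | intermediate
7 | formaldehyde | C=O | starting material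
8 | 6,8-dimethoxy-4,4-dimethylnaphthalene-1,3(2H,4H)-dione (present as its sodium enolate) | COc1cc(OC)c2c(c1)C(C)(C)C(=O)CC2=O | intermediate (not isolated)
9 | 6,8-dimethoxy-4,4-dimethyl-2-methylidenenaphthalene-1,3(2H,4H)-dione | COc1cc(OC)c2c(c1)C(C)(C)C(=O)C(=C)C2=O | intermediate (not isolated)
10 | 2,2'-methylenebis(3-hydroxy-6,8-dimethoxy-4,4-dimethylnaphthalen-1(4H)-one) | COc1cc(OC)c2c(c1)C(C)(C)C(O)=C(CC1=C(O)C(C)(C)c3cc(OC)cc(OC)c3C1=O)C2=O | intermediate
11 | 2,2'-methylenebis(3,6,8-trihydroxy-4,4-dimethylnaphthalen-1(4H)-one) | Oc1cc(O)c2c(c1)C(C)(C)C(O)=C(CC1=C(O)C(C)(C)c3cc(O)cc(O)c3C1=O)C2=O | intermediate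
12 | 2,2'-methylenebis(7-acetyl-3,6,8-trihydroxy-4,4-dimethylnaphthalen-1(4H)-one) | CC(=O)c1c(O)cc2c(c1O)C(=O)C(CC1=C(O)C(C)(C)c3cc(O)c(C(C)=O)c(O)c3C1=O)=C(O)C2(C)C | target

Total step count: 6. Longest linear sequence: 6 steps (1 to 12).

**Steps most likely to fail**

Step 6. What may go wrong: acetylation on the phenol and enol oxygens in place of C7, incomplete reaction of the second half, and acid- and anhydride-promoted cyclodehydration of the two C3 enols across C9. Fallback: the ring acetyl is put in before the dimer exists and is carried through the key step as a spectator. Setting out from 6, Friedel–Crafts acetylation with AcCl and SnCl4 in CH2Cl2 at 0 °C should take place at the ring position between the two methoxy groups, because the only other free position is flanked by the quaternary benzylic carbon, and give methyl 2-(2,4-diacetyl-3,5-dimethoxyphenyl)-2-methylpropanoate F1. Under the conditions of step 4 only the acetyl group next to the ester chain can close a ring, so F1 should pass through 7-acetyl-6,8-dimethoxy-4,4-dimethylnaphthalene-1,3(2H,4H)-dione F2 and 7-acetyl-6,8-dimethoxy-4,4-dimethyl-2-methylidenenaphthalene-1,3(2H,4H)-dione F3, neither isolated, to 2,2'-methylenebis(7-acetyl-3-hydroxy-6,8-dimethoxy-4,4-dimethylnaphthalen-1(4H)-one) F4. The acetate buffer keeps the spectator methyl ketone from reacting with formaldehyde. BBr3 in CH2Cl2 then cleaves the four ethers of F4, each of which is now ortho to a carbonyl group, and the route is rejoined at the target 12.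

Step 4. What may go wrong: slow acyl substitution at the neopentyl-type ester under reversible methoxide conditions, and loss of formaldehyde to hydroxymethylation that does not eliminate or to Cannizzaro disproportionation before the dione is fully formed. Fallback: the two events are separated and C9 is delivered as an iminium ion. Setting out from 6, KOtBu in THF closes ring B irreversibly and acidification allows 8 to be isolated. Half of 8 is treated with dimethylmethyleneiminium iodide (Eschenmoser's salt) and Et3N in CH2Cl2 to give the Mannich base 2-[(dimethylamino)methyl]-3-hydroxy-6,8-dimethoxy-4,4-dimethylnaphthalen-1(4H)-one F5. Heating F5 with the other half of 8 in toluene at 110 °C should expel dimethylamine, form 9 and trap it by Michael addition, which rejoins the route at 10.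

Step 3. What may go wrong: loss of the enol ether mask before both methyl groups are in place (on isolation of 4 or through adventitious acid), after which the free methyl ketone would condense with the still enolisable arylacetate and aromatise; or stalling after the first methylation. Fallback: the quaternary carbon is built before the ketone is introduced. Setting out from 2, NaH and MeI in DMF give methyl 2-(2-bromo-3,5-dimethoxyphenyl)-2-methylpropanoate F6. The now doubly ortho-hindered bromide is coupled with 3 using Pd(P(t-Bu)3)2 and CsF in 1,4-dioxane at 100 °C to give 5, and 1 M HCl in the work-up hydrolyses 5, rejoining the route at 6.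

**Further compounds**
F1 | step 6 | methyl 2-(2,4-diacetyl-3,5-dimethoxyphenyl)-2-methylpropanoate | COC(=O)C(C)(C)c1cc(OC)c(C(C)=O)c(OC)c1C(C)=O
F2 | step 6 | 7-acetyl-6,8-dimethoxy-4,4-dimethylnaphthalene-1,3(2H,4H)-dione | COc1cc2c(c(OC)c1C(C)=O)C(=O)CC(=O)C2(C)C
F3 | step 6 | 7-acetyl-6,8-dimethoxy-4,4-dimethyl-2-methylidenenaphthalene-1,3(2H,4H)-dione | COc1cc2c(c(OC)c1C(C)=O)C(=O)C(=C)C(=O)C2(C)C
F4 | step 6 | 2,2'-methylenebis(7-acetyl-3-hydroxy-6,8-dimethoxy-4,4-dimethylnaphthalen-1(4H)-one) | CC(=O)c1c(OC)cc2c(c1OC)C(=O)C(CC1=C(O)C(C)(C)c3cc(OC)c(C(C)=O)c(OC)c3C1=O)=C(O)C2(C)C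
F5 | step 4 | 2-[(dimethylamino)methyl]-3-hydroxy-6,8-dimethoxy-4,4-dimethylnaphthalen-1(4H)-one | CN(C)CC1=C(O)C(C)(C)c2cc(OC)cc(OC)c2C1=O
F6 | step 3 | methyl 2-(2-bromo-3,5-dimethoxyphenyl)-2-methylpropanoate | COC(=O)C(C)(C)c1cc(OC)cc(OC)c1Br
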